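**Plan**

- Retrosynthesis: the two phenols and the 1,3-diol are unmasked last. The array C1(OH)–C2–C3H2(OH), with the guaiacyl ring on C1 and the syringyl ring on C2, maps atom for atom onto O3–C4–C5–C6–O1 of a trans-4,5-diaryl-1,3-dioxane whose C2 is a formaldehyde carbon; this is the feature that permits a Prins annulation.
- The dioxane is cut at C5–C6 (diol C2–C3) and C4–O3 (diol C1–O) into an E-stilbene and two formaldehyde units. The stilbene is cut at the vinyl–aryl bond on the syringyl side into a styrene and an aryl bromide.
- Forward: Wittig methylenation and phenol pivaloylation give the two halves, a Heck coupling joins the chain, and the asymmetric Prins annulation closes the only ring built in the route. Benzyl-to-acetyl exchange, formal cleavage at the acetal carbon and ester methanolysis then release the target.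
- Stereochemistry: C2 (dioxane C5) comes from the face selectivity of a confined chiral Brønsted acid; C1 (dioxane C4) comes from suprafacial addition to the E olefin (trans, both aryl groups equatorial). No later step breaks a bond at either centre.

Key step: step 4

Remark 1: the target is read as (1S,2S), which corresponds to the trans-(4S,5S)-dioxane. The sense of induction of the confined acid on this internal diaryl olefin cannot be predicted with confidence, so the catalyst antipode that leads to the (4S,5S)-dioxane is assumed to be chosen in a pilot run (both antipodes derive from (R)- or (S)-BINOL).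

Remark 2: 4-benzyloxy-3-methoxybenzaldehyde (O-benzylvanillin) and 4-bromo-2,6-dimethoxyphenol are taken as commercial materials.

**Route**

Step 1
Reactants: 1 4-(benzyloxy)-3-methoxybenzaldehyde
Product: 2 4-benzyloxy-3-methoxystyrene
Conditions: Ph3PCH3Br, KOtBu, THF, 0 °C → rt
Reagents that add atoms: methyltriphenylphosphonium bromide, C[P+](c1ccccc1)(c1ccccc1)c1ccccc1.[Br-]
Why: Wittig methylenation of a non-enolisable aromatic aldehyde with the unstabilised ylide is reliable and leaves the benzyl ether untouched.

Step 2
Reactants: 3 4-bromo-2,6-dimethoxyphenol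
Product: 4 4-bromo-2,6-dimethoxyphenyl pivalate
Conditions: PivCl, Et3N, DMAP (cat.), CH2Cl2, 0 °C → rt
Reagents that add atoms: pivaloyl chloride, CC(C)(C)C(Cl)=O
Why: DMAP-catalysed O-acylation of the phenol should proceed despite the two flanking methoxy groups, and the pivalate both masks the phenol for the palladium step and makes the syringyl ring the electron-poorer aryl group.

Step 3
Reactants: 2 4-benzyloxy-3-methoxystyrene; 4 4-bromo-2,6-dimethoxyphenyl pivalate
Product: 5 (E)-4-[2-(4-benzyloxy-3-methoxyphenyl)ethenyl]-2,6-dimethoxyphenyl pivalate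
Conditions: Pd(OAc)2 (cat.), P(o-tol)3, Et3N, DMF, 100 °C
Reagents that add atoms: none
Why: Mizoroki–Heck arylation at the terminal styrene carbon followed by syn β-hydride elimination should give the E-stilbene; the bromide has no ortho substituent and the pivalate and benzyl ether tolerate Et3N in DMF.

Step 4
Reactants: 5 (E)-4-[2-(4-benzyloxy-3-methoxyphenyl)ethenyl]-2,6-dimethoxyphenyl pivalate; 6 paraformaldehyde (two CH2O units incorporated)
Product: 7 (4S,5S)-4-(4-benzyloxy-3-methoxyphenyl)-5-(3,5-dimethoxy-4-pivaloyloxyphenyl)-1,3-dioxane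
Conditions: (CH2O)n (5 equiv), confined chiral BINOL-derived imino-imidodiphosphate Brønsted acid (5 mol%), cyclohexane/CHCl3, 25–40 °C
Reagents that add atoms: formaldehyde (from paraformaldehyde 6, two units), C=O
Why: The chiral acid depolymerises paraformaldehyde and holds a protonated formaldehyde dimer (an HOCH2–O–CH2+ equivalent) as a tight ion pair; the olefin carbon bearing the pivaloyloxy-dimethoxyphenyl ring attacks its CH2 terminus (new C5–C6 bond) while the terminal hydroxyl oxygen collapses onto the benzylic carbon next to the benzyloxy-methoxyphenyl ring (new C4–O3 bond) in one suprafacial but strongly asynchronous event. The closest known reaction type is the Brønsted-acid-catalysed asymmetric intermolecular Prins reaction of aryl olefins with paraformaldehyde to 4-aryl-1,3-dioxanes, supported by the classical acid-mediated Prins reaction of 1,2-disubstituted aryl olefins, which gives trans-4,5-disubstituted 1,3-dioxanes; the present internal diaryl olefin is a more demanding member of that class. The single ring closed is the 1,3-dioxane, formed as a formal [4+2] annulation in which a six-membered chair-like array ends with oxygen capture of the incipient benzylic cation and places both aryl groups equatorial. C5 is set by the olefin face that the chiral anion pocket exposes to C–C bond formation (catalyst control), and C4 follows from syn addition across the E double bond, which turns the E geometry into the trans (4S,5S) relationship; trans is also the diequatorial thermodynamic isomer, so reversible ionisation of the C4–O bond would reclose to the same product. The step needs regioselectivity (C–C bond at the syringyl-side carbon, C–O bond at the guaiacyl-side carbon), which is secured by the para benzyloxy donor stabilising positive charge at C4 against the ester-deactivated, twisted pivaloyloxy ring with two inductively withdrawing meta methoxy groups; it also needs chemoselectivity for the olefin over ring hydroxymethylation, which the mild confined acid and the higher nucleophilicity of the stilbene π bond should provide.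

Step 5
Reactants: 7 (4S,5S)-4-(4-benzyloxy-3-methoxyphenyl)-5-(3,5-dimethoxy-4-pivaloyloxyphenyl)-1,3-dioxane
Product: 8 (4S,5S)-4-(4-hydroxy-3-methoxyphenyl)-5-(3,5-dimethoxy-4-pivaloyloxyphenyl)-1,3-dioxane
Conditions: H2 (1 atm), 10% Pd/C, EtOAc, rt
Reagents that add atoms: none
Why: Catalytic hydrogenolysis of an aryl benzyl ether under neutral conditions is much faster than cleavage of the ring benzylic C4–O bond, as in debenzylation of lignin-type benzylic alcohols, and the pivalate, the formal and both stereocentres should be untouched.

Step 6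
Reactants: 8 (4S,5S)-4-(4-hydroxy-3-methoxyphenyl)-5-(3,5-dimethoxy-4-pivaloyloxyphenyl)-1,3-dioxane
Product: 9 (4S,5S)-4-(4-acetoxy-3-methoxyphenyl)-5-(3,5-dimethoxy-4-pivaloyloxyphenyl)-1,3-dioxane
Conditions: Ac2O, pyridine, DMAP (cat.), CH2Cl2, rt
Reagents that add atoms: acetic anhydride, CC(=O)OC(C)=O
Why: Standard O-acetylation of the phenol, which lowers the donor power of the guaiacyl ring so that the benzylic C4–O bond should no longer ionise in the acetal cleavage that follows.

Step 7
Reactants: 9 (4S,5S)-4-(4-acetoxy-3-methoxyphenyl)-5-(3,5-dimethoxy-4-pivaloyloxyphenyl)-1,3-dioxane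
Product: 11 (1S,2S)-1-(4-acetoxy-3-methoxyphenyl)-2-(3,5-dimethoxy-4-pivaloyloxyphenyl)propane-1,3-diol, via N-(alkoxymethyl)-2,2'-bipyridinium triflate 10 (not isolated)
Conditions: TMSOTf, 2,2'-bipyridyl, CH2Cl2, 0 °C → rt; then H2O, rt
Reagents that add atoms: none
Why: Silyl triflate/2,2'-bipyridyl cleavage of a methylene acetal, in which TMSOTf silylates the less hindered O1, bipyridyl traps the resulting oxocarbenium carbon as an N-(alkoxymethyl)pyridinium salt and water then hydrolyses this N,O-acetal and the primary silyl ether; bonds are broken only at the acetal carbon and at silicon, so the (1S,2S) centres and both aryl esters should be kept.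

Step 8
Reactants: 11 (1S,2S)-1-(4-acetoxy-3-methoxyphenyl)-2-(3,5-dimethoxy-4-pivaloyloxyphenyl)propane-1,3-diol
Product: 12 (1S,2S)-1-(4-hydroxy-3-methoxyphenyl)-2-(4-hydroxy-3,5-dimethoxyphenyl)propane-1,3-diol
Conditions: NaOMe, MeOH, 0 °C → rt, Ar; then AcOH
Reagents that add atoms: none
Why: Zemplén-type base-mediated transesterification of the two aryl esters should free both phenols at room temperature, where the p-hydroxybenzylic alcohol does not go on to a quinone methide, so the configuration at C1 and C2 is kept.

**Compound list**

1 | 4-(benzyloxy)-3-methoxybenzaldehyde (O-benzylvanillin) | COc1cc(C=O)ccc1OCc1ccccc1 | starting material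
2 | 4-benzyloxy-3-methoxystyrene | COc1cc(C=C)ccc1OCc1ccccc1 | intermediate
3 | 4-bromo-2,6-dimethoxyphenol | COc1cc(Br)cc(OC)c1O | starting material
4 | 4-bromo-2,6-dimethoxyphenyl pivalate | COc1cc(Br)cc(OC)c1OC(=O)C(C)(C)C | intermediate
5 | (E)-4-[2-(4-benzyloxy-3-methoxyphenyl)ethenyl]-2,6-dimethoxyphenyl pivalate | COc1cc(/C=C/c2cc(OC)c(OC(=O)C(C)(C)C)c(OC)c2)ccc1OCc1ccccc1 | intermediate
6 | paraformaldehyde (source of formaldehyde) | C=O | starting material
7 | (4S,5S)-4-(4-benzyloxy-3-methoxyphenyl)-5-(3,5-dimethoxy-4-pivaloyloxyphenyl)-1,3-dioxane (trans) | COc1cc([C@H]2OCOC[C@@H]2c3cc(OC)c(OC(=O)C(C)(C)C)c(OC)c3)ccc1OCc1ccccc1 | intermediate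
8 | (4S,5S)-4-(4-hydroxy-3-methoxyphenyl)-5-(3,5-dimethoxy-4-pivaloyloxyphenyl)-1,3-dioxane | COc1cc([C@H]2OCOC[C@@H]2c3cc(OC)c(OC(=O)C(C)(C)C)c(OC)c3)ccc1O | intermediate
9 | (4S,5S)-4-(4-acetoxy-3-methoxyphenyl)-5-(3,5-dimethoxy-4-pivaloyloxyphenyl)-1,3-dioxane | COc1cc([C@H]2OCOC[C@@H]2c3cc(OC)c(OC(=O)C(C)(C)C)c(OC)c3)ccc1OC(C)=O | intermediate
10 | 1-{[(1S,2S)-1-(4-acetoxy-3-methoxyphenyl)-2-(3,5-dimethoxy-4-pivaloyloxyphenyl)-3-(trimethylsilyloxy)propoxy]methyl}-2,2'-bipyridin-1-ium triflate | COc1cc([C@@H](OC[n+]3ccccc3-c3ccccn3)[C@H](CO[Si](C)(C)C)c2cc(OC)c(OC(=O)C(C)(C)C)c(OC)c2)ccc1OC(C)=O.[O-]S(=O)(=O)C(F)(F)F | intermediate (not isolated)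
11 | (1S,2S)-1-(4-acetoxy-3-methoxyphenyl)-2-(3,5-dimethoxy-4-pivaloyloxyphenyl)propane-1,3-diol | COc1cc([C@@H](O)[C@H](CO)c2cc(OC)c(OC(=O)C(C)(C)C)c(OC)c2)ccc1OC(C)=O | intermediate
12 | (1S,2S)-1-(4-hydroxy-3-methoxyphenyl)-2-(4-hydroxy-3,5-dimethoxyphenyl)propane-1,3-diol | COc1cc([C@@H](O)[C@H](CO)c2cc(OC)c(O)c(OC)c2)ccc1O | target

**Step count**

Total: 8 steps. Longest linear sequence: 7 steps (1 → 2 → 5 → 7 → 8 → 9 → 11 → 12; steps 1, 3, 4, 5, 6, 7 and 8).

**Steps most likely to fail**

Step 4. The bulky internal diaryl olefin may fit the confined acid pocket less well than a simple styrene, which would show as slow turnover or poor facial selectivity. Electrophilic hydroxymethylation of the electron-rich benzyloxy-methoxy ring may also compete with addition to the olefin. The fallback sets out from 5 and comes back at 7, and takes the absolute configuration from resolution instead of catalysis. Stilbene 5 would be treated with paraformaldehyde and a catalytic achiral strong acid (Tf2NH, CH2Cl2, 0 °C) in a classical Prins reaction. The same electronic bias and the same syn addition should then give racemic trans-4-(4-benzyloxy-3-methoxyphenyl)-5-(3,5-dimethoxy-4-pivaloyloxyphenyl)-1,3-dioxane F1. Its enantiomers would be separated by preparative supercritical-fluid chromatography on a polysaccharide chiral stationary phase, and the (4S,5S) enantiomer is 7.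

Step 7. The silyl triflate may ionise the benzylic C–O bond instead of the acetal, with loss of configuration at C1 or elimination, or the cleavage may stall at mixed formals. The fallback sets out from 9 and comes back at 12. Acetolysis of 9 (Ac2O, AcOH, catalytic H2SO4, 0 °C) would open the formal by acylation of the less hindered oxygen and capture of the acetal carbon by acetate. This should give [(1S,2S)-3-acetoxy-1-(4-acetoxy-3-methoxyphenyl)-2-(3,5-dimethoxy-4-pivaloyloxyphenyl)propoxy]methyl acetate F2, in which the benzylic oxygen is never a free alcohol under acid. The conditions of step 8 (NaOMe, MeOH) would then remove the three acetates and the pivalate and collapse the resulting hemiformal, giving 12 directly.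

Step 5. Hydrogenolytic opening of the dioxane at the benzylic C4–O bond may compete with O-debenzylation, especially once the free phenol has formed. The fallback sets out from 4 and comes back at 8, and replaces the benzyl group by a fluoride-labile silyl ether so that no reductive step is needed. Commercial 2-methoxy-4-vinylphenol would be silylated (TIPSCl, imidazole, DMF) to triisopropyl(2-methoxy-4-vinylphenoxy)silane F3. Heck coupling of F3 with 4 under the conditions of step 3 should give (E)-4-{2-[3-methoxy-4-(triisopropylsilyloxy)phenyl]ethenyl}-2,6-dimethoxyphenyl pivalate F4, in which the silyloxy group is still a far better donor than the acyloxy ring. The Prins annulation of step 4 would convert F4 into (4S,5S)-5-(3,5-dimethoxy-4-pivaloyloxyphenyl)-4-[3-methoxy-4-(triisopropylsilyloxy)phenyl]-1,3-dioxane F5. Desilylation (TBAF buffered with AcOH, THF, 0 °C) would then give phenol 8.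

**Further compounds**

F1 | step 4 | racemic trans-4-(4-benzyloxy-3-methoxyphenyl)-5-(3,5-dimethoxy-4-pivaloyloxyphenyl)-1,3-dioxane (1:1 mixture of the 4S,5S and 4R,5R enantiomers) | COc1cc([C@H]2OCOC[C@@H]2c3cc(OC)c(OC(=O)C(C)(C)C)c(OC)c3)ccc1OCc1ccccc1.COc1cc([C@@H]2OCOC[C@H]2c3cc(OC)c(OC(=O)C(C)(C)C)c(OC)c3)ccc1OCc1ccccc1
F2 | step 7 | [(1S,2S)-3-acetoxy-1-(4-acetoxy-3-methoxyphenyl)-2-(3,5-dimethoxy-4-pivaloyloxyphenyl)propoxy]methyl acetate | COc1cc([C@@H](OCOC(C)=O)[C@H](COC(C)=O)c2cc(OC)c(OC(=O)C(C)(C)C)c(OC)c2)ccc1OC(C)=O
F3 | step 5 | triisopropyl(2-methoxy-4-vinylphenoxy)silane | COc1cc(C=C)ccc1O[Si](C(C)C)(C(C)C)C(C)C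
F4 | step 5 | (E)-4-{2-[3-methoxy-4-(triisopropylsilyloxy)phenyl]ethenyl}-2,6-dimethoxyphenyl pivalate | COc1cc(/C=C/c2cc(OC)c(OC(=O)C(C)(C)C)c(OC)c2)ccc1O[Si](C(C)C)(C(C)C)C(C)C
F5 | step 5 | (4S,5S)-5-(3,5-dimethoxy-4-pivaloyloxyphenyl)-4-[3-methoxy-4-(triisopropylsilyloxy)phenyl]-1,3-dioxane | COc1cc([C@H]2OCOC[C@@H]2c3cc(OC)c(OC(=O)C(C)(C)C)c(OC)c3)ccc1O[Si](C(C)C)(C(C)C)C(C)C
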